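Atoms are numbered along the fifteen-carbon chain: C1≡C2 is the alkyne and C14–C15 the ethyl group. O(a) bridges C3/C6, O(b) bridges C4/C7 and O(c) bridges C9/C13. Read from the SMILES, the target is 3S,4R,6R,7S,8R,9R,10R,12S,13R.

## The problem

The fifteen-carbon chain is folded into a 2,5-dioxabicyclo[2.2.1]heptane (C3–C7 with O(a) and O(b)) that is joined through the bromomethine C8 to a 2,6-cis oxane (C9–C13 with O(c)). On the bicycle the ethynyl group at C3 is exo, whereas C8 at C7 is endo on the concave face, which is the awkward centre. Because C8–Br lies between two ether carbons, substitution there is poor and the bond should come from an alkene addition; the anti relationship to O(b) demands a Z-C7=C8 alkene, and a Z alkene resists placing C8 cis to the C6 oxygen (allylic 1,3-strain). The oxane carries four equatorial substituents, and O(c) is flanked on both sides by a trans C–O/C–Br pair (O(c)–C9/C10–Br and O(c)–C13/C12–Br) with only the C11 methylene between them. That pattern is what remains when an oxirane oxygen on C9/C10 bridges to C13 of a bromonium ion at C12=C13 and bromide returns to C10, and this feature makes the key step possible. Control can flow as follows: C9 (from an asymmetric epoxidation) governs C10, C12 and C13; C6 governs C7 and C8; C4 comes from the chiral pool; C3 is set by the convex face of the bicycle. Three secondary bromides (E2, β-oxygen participation), a strained bis-ether and a terminal propargylic ether rule out strong bases and halophilic Lewis acids late in the route, so the alkyne is introduced last.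

## Retrosynthesis

**C3–C2 bond (25 ⇐ 24 ⇐ 22 ⇐ 20).** The ethynyl group is cut from C3. Cutting O(a)–C3 instead would need substitution with retention at a propargylic carbon. Cutting the C–C bond lets the bicyclic oxocarbenium ion 23 (from lactol acetate 22) take the alkynyl nucleophile on its open exo face, since the endo face is blocked by the C8 side chain. Acetate 22 comes from lactone 20 by reductive acetylation through aluminium lactolate 21. The silylalkyne 24 is desilylated to 25.

**O(a)–C6 bond (20 ⇐ 19).** The lactone C–O bond at C6 is cut with inversion. The precursor 19 then has its C6 hydroxyl trans to the C7 side chain, which is the arrangement a Z alkene gives naturally in the preceding ring closure. The forward reaction must be an invertive intramolecular esterification of a trans hydroxy acid.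

**O(b)–C7 and C8–Br (19 ⇐ 18 ⇐ 17).** Acid 19 comes from primary alcohol 18. In 18 the O(b)–C7 and C8–Br bonds are cut together, back to Z-alkenyl triol 17. This forms the bromide between two ether carbons by addition, not substitution. The forward 5-exo bromoetherification needs O4 to arrive on one alkene face only, which the 6S carbinol secures.

**C6–C7 bond (17 ⇐ 16 ⇐ 15 ⇐ 12 + 14).** Triol 17 is the deprotected acetonide 16, and the Z alkene of 16 comes from alkyne 15. Cutting C6–C7 of 15 gives oxane alkyne 12 and aldehyde 14 (one step from commercial alcohol 13). The two halves are of similar size, and the alkynylation sets C6 by ligand control.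

**C8 adjustment (12 ⇐ 11 ⇐ 10 ⇐ 9).** Alkyne 12 comes from aldehyde 11, alcohol 10 and silyl ether 9 by functional-group changes only.

**O(c)–C13, C12–Br and C10–Br (9 ⇐ 8 ⇐ 7 ⇐ 6), the key cut.** All three bonds are removed at once, back to the acyclic epoxy alkene 6 plus Br2, through bromonium ion 7 and oxonium ion 8. Compound 6 has two stereocentres and no ring other than the oxirane. Compound 9 has the oxane, four stereocentres and two of the three bromides. Cutting the C–Br bonds one by one (substitution on a preformed diol) would need a separate stereocontrolled step for each centre.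

**Epoxy alkene (6 ⇐ 5 ⇐ 4 ⇐ 3 ⇐ 1 + 2).** Compound 6 is the silyl ether of epoxy alcohol 5, from dienol 4 by asymmetric epoxidation. Dienol 4 comes from enynol 3, made from propargyl alcohol 1 and allylic bromide 2.

## Roads not taken

**Alternative 1:** (the most obvious) Cut every C–Br bond back to a C–OH bond. The oxane would be built by a conventional oxa-cyclisation as diol A1 with axial hydroxyls at C10 and C12, and both converted to equatorial bromides by SN2 inversion. C8–Br would be made the same way from a C8 carbinol after fragment coupling. This needs three separate displacements at carbons β to ether oxygen. Two are on the same ring and one lies between two ether carbons, where elimination and oxygen participation compete. Each of the oxane stereocentres also costs its own step. The chosen plan makes all three C–Br bonds by anti addition and sets C10, C12 and C13 in one operation.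

**Alternative 2:** Cut O(a)–C3 and O(b)–C4, back to the bromo diol enyne A2. The forward step would be epoxidation (or Br+ activation) of the enyne, 5-exo attack of O7 at C4 and propargylic etherification by O6. A2 contains a free C7–OH next to C8–Br, which closes to an epoxide with any base. Br+ on a 1,3-enyne tends to give bromoallenes. Closing O(a)–C3 from the resulting propargylic alcohol would need a cobalt-stabilised cation. The C7–O and C8–Br bonds would also still have to be set in a separate operation. The chosen plan never exposes a free bromohydrin and forms O(b)–C7 and C8–Br in the same step.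

**Alternative 3:** Close the bicycle last by bromoetherification of ring-A alcohol A3 (O4–H onto the Z-C7=C8 alkene). It is one step shorter on paper. The endo product, however, requires the O(a)–C6 bond to eclipse the alkene on the side of the Z substituent C9. Allylic 1,3-strain favours the rotamer with H6 there, which leads to the exo C7 epimer, and an E alkene would give the wrong C8 configuration. The chosen plan uses the same strain with the opposite C6 configuration and corrects C6 afterwards by invertive lactonisation.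

Key step: step 5

Remark (assumed): the ligand in step 10 is written as (R,R)-ProPhenol by analogy. If the sense proves opposite, (S,S)-ProPhenol is used, since the product must be the 6S carbinol.

## Route

Step 1
Reactants: 1 prop-2-yn-1-ol; 2 (E)-1-bromopent-2-ene
Product: 3 (E)-oct-5-en-2-yn-1-ol
Conditions: CuI (10 mol%), NaI (20 mol%), K2CO3, DMF, rt
Reagents that add atoms: none
Why: Copper-catalysed coupling of a terminal alkyne with a primary allylic bromide should give the skipped enyne by direct substitution; the E geometry of 2 is carried over.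

Step 2
Reactants: 3 (E)-oct-5-en-2-yn-1-ol
Product: 4 (2E,5E)-octa-2,5-dien-1-ol
Conditions: NaAlH2(OCH2CH2OCH3)2, THF, 0 °C to rt; aq. KNaC4H4O6 (potassium sodium tartrate)
Reagents that add atoms: none
Why: Hydroxyl-directed trans-hydroalumination of a propargylic alcohol gives the E allylic alcohol; the isolated alkene is not touched.

Step 3
Reactants: 4 (2E,5E)-octa-2,5-dien-1-ol
Product: 5 [(2S,3S)-3-[(E)-pent-2-en-1-yl]oxiran-2-yl]methanol
Conditions: Ti(OiPr)4 (10 mol%), L-(+)-diisopropyl tartrate (12 mol%), t-BuOOH, 4 Å sieves, CH2Cl2, −20 °C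
Reagents that add atoms: tert-butyl hydroperoxide CC(C)(C)OO
Why: Sharpless asymmetric epoxidation acts only on the allylic alcohol alkene; with the L-(+)-tartrate an E allylic alcohol gives the (2S,3S) epoxide, which fixes C9 and (before its later inversion) C10.

Step 4
Reactants: 5 [(2S,3S)-3-[(E)-pent-2-en-1-yl]oxiran-2-yl]methanol
Product: 6 tert-butyl{[(2S,3S)-3-[(E)-pent-2-en-1-yl]oxiran-2-yl]methoxy}diphenylsilane
Conditions: t-BuPh2SiCl, imidazole, CH2Cl2, 0 °C to rt
Reagents that add atoms: tert-butyl(chloro)diphenylsilane CC(C)(C)[Si](Cl)(c1ccccc1)c1ccccc1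
Why: Standard silylation; the bulky, non-participating silyl ether removes the free hydroxyl (no Payne-type participation) and keeps C9 inductively deactivated for the key step.

Step 5
Reactants: 6 tert-butyl{[(2S,3S)-3-[(E)-pent-2-en-1-yl]oxiran-2-yl]methoxy}diphenylsilane
Product: 9 tert-butyl{[(2S,3R,5S,6R)-3,5-dibromo-6-ethyloxan-2-yl]methoxy}diphenylsilane, via bromonium ion 7 (not isolated), via bicyclic oxonium ion 8 (not isolated)
Conditions: Br2 (1.0 equiv, slow addition), CH2Cl2/(CF3)2CHOH 4:1, −40 °C; then ZnBr2 (10 mol%), 0 °C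
Reagents that add atoms: bromine BrBr
Why: Proposed new method: Br+ adds reversibly to the only alkene to give 7; the oxirane oxygen, three atoms from C12, opens 7 at C13 anti to bromine to give the 1-oxoniabicyclo[3.1.0]hexane 8, and bromide then opens 8 at the ring-fusion carbon C10 with inversion, so that 9 has exactly the atoms of 6 plus Br2. The closest known reaction types are bromonium-initiated epoxide-opening cascades and the transannular oxirane participation in bromination of cycloocta-1,5-diene monoepoxide; new here is termination by bromide at the fusion carbon of a homoallylic epoxide. The O(c)–C13 bond forms by 5-endo attack on the bromonium ion (five-membered ring of 8), and the oxane arises when the C10–O bond breaks, a net 6-endo closure. C9 is untouched from step 3; C10 is inverted by SN2, so its bromide is trans to the C9 substituent; C12 and C13 follow from anti addition to the E alkene, so bromide and ethyl are trans. The 2,6-cis relation (C13 against C9) depends on the alkene face: in 8 the ethyl group should prefer the convex face, away from the three-membered ring, and that face leads to the all-equatorial product. The step needs bromide to attack C10 and not C9: C9 carries the electron-withdrawing, bulky CH2OSi group (as in the C3-selective opening of 2,3-epoxy alcohol derivatives), and opening at C13 relieves no small-ring strain. Any ring-contracted oxolane formed by attack at C9 is a β-bromo ether that can re-enter 8 under ZnBr2 and drain to the more stable all-equatorial oxane. The hydrogen-bonding cosolvent lowers the nucleophilicity of bromide so that oxirane participation can outrun simple dibromide formation.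

Step 6
Reactants: 9 tert-butyl{[(2S,3R,5S,6R)-3,5-dibromo-6-ethyloxan-2-yl]methoxy}diphenylsilane
Product: 10 [(2S,3R,5S,6R)-3,5-dibromo-6-ethyloxan-2-yl]methanol
Conditions: HF·pyridine, THF/pyridine, 0 °C to rt
Reagents that add atoms: none
Why: Fluoride cleavage of the silyl ether under weakly acidic conditions, which the secondary bromides tolerate.

Step 7
Reactants: 10 [(2S,3R,5S,6R)-3,5-dibromo-6-ethyloxan-2-yl]methanol
Product: 11 (2S,3R,5S,6R)-3,5-dibromo-6-ethyloxane-2-carbaldehyde
Conditions: Dess–Martin periodinane, CH2Cl2, 0 °C to rt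
Reagents that add atoms: none
Why: Dess–Martin oxidation is neutral and should not epimerise C9 (the formyl group is already equatorial) or eliminate HBr.

Step 8
Reactants: 11 (2S,3R,5S,6R)-3,5-dibromo-6-ethyloxane-2-carbaldehyde
Product: 12 (2R,3S,5R,6S)-3,5-dibromo-2-ethyl-6-ethynyloxane
Conditions: dimethyl (1-diazo-2-oxopropyl)phosphonate, K2CO3, MeOH, 0 °C to rt
Reagents that add atoms: dimethyl (1-diazo-2-oxopropyl)phosphonate CC(=O)C(=[N+]=[N-])P(=O)(OC)OC
Why: Seyferth–Gilbert homologation in the Ohira–Bestmann form turns the aldehyde into the terminal alkyne with one added carbon; the C10 bromide is equatorial and so not aligned for E1cB loss from the C9 enolate, and equatorial C9 is the thermodynamic configuration.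

Step 9
Reactants: 13 2-[(4R)-2,2-dimethyl-1,3-dioxolan-4-yl]ethan-1-ol
Product: 14 2-[(4R)-2,2-dimethyl-1,3-dioxolan-4-yl]acetaldehyde
Conditions: Dess–Martin periodinane, CH2Cl2, 0 °C to rt
Reagents that add atoms: none
Why: Mild oxidation of the primary alcohol; the stereocentre (the future C4) is not adjacent to the carbonyl and the aldehyde is used crude.

Step 10
Reactants: 12 (2R,3S,5R,6S)-3,5-dibromo-2-ethyl-6-ethynyloxane; 14 2-[(4R)-2,2-dimethyl-1,3-dioxolan-4-yl]acetaldehyde
Product: 15 (2S)-4-[(2S,3R,5S,6R)-3,5-dibromo-6-ethyloxan-2-yl]-1-[(4R)-2,2-dimethyl-1,3-dioxolan-4-yl]but-3-yn-2-ol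
Conditions: Zn(CH3)2, (R,R)-ProPhenol (20 mol%), Ph3P=O (40 mol%), toluene, 0 °C
Reagents that add atoms: none
Why: ProPhenol/dinuclear-zinc catalysed addition of a terminal alkyne to an aliphatic aldehyde; the new C6 carbinol (6S) is set by the ligand, and the non-basic zinc alkynylide leaves the bromides and the acetonide alone.

Step 11
Reactants: 15 (2S)-4-[(2S,3R,5S,6R)-3,5-dibromo-6-ethyloxan-2-yl]-1-[(4R)-2,2-dimethyl-1,3-dioxolan-4-yl]but-3-yn-2-ol
Product: 16 (2S,3Z)-4-[(2S,3R,5S,6R)-3,5-dibromo-6-ethyloxan-2-yl]-1-[(4R)-2,2-dimethyl-1,3-dioxolan-4-yl]but-3-en-2-ol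
Conditions: H2 (1 atm), Pd/CaCO3 poisoned with Pb(OAc)2 (Lindlar catalyst), quinoline, EtOAc, rt
Reagents that add atoms: none
Why: Lindlar semihydrogenation gives the Z alkene by syn addition; this is the only alkyne in the molecule, and secondary alkyl bromides survive the poisoned catalyst.

Step 12
Reactants: 16 (2S,3Z)-4-[(2S,3R,5S,6R)-3,5-dibromo-6-ethyloxan-2-yl]-1-[(4R)-2,2-dimethyl-1,3-dioxolan-4-yl]but-3-en-2-ol
Product: 17 (2R,4S,5Z)-6-[(2S,3R,5S,6R)-3,5-dibromo-6-ethyloxan-2-yl]hex-5-ene-1,2,4-triol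
Conditions: AcOH/H2O 4:1, rt
Reagents that add atoms: none
Why: Mild acetal hydrolysis frees the C4 hydroxyl as the nucleophile for the next step; the Z allylic alcohol and the secondary bromides are stable to aqueous acetic acid at room temperature.

Step 13
Reactants: 17 (2R,4S,5Z)-6-[(2S,3R,5S,6R)-3,5-dibromo-6-ethyloxan-2-yl]hex-5-ene-1,2,4-triol
Product: 18 (2S,3S,5R)-2-{(R)-bromo[(2R,3R,5S,6R)-3,5-dibromo-6-ethyloxan-2-yl]methyl}-5-(hydroxymethyl)oxolan-3-ol
Conditions: N-bromosuccinimide, MeCN, −30 to 0 °C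
Reagents that add atoms: N-bromosuccinimide O=C1CCC(=O)N1Br
Why: 5-exo bromoetherification: anti addition of O4 (at C7) and bromine (at C8) across the Z alkene gives the required 7S,8R pair. Allylic 1,3-strain keeps H6 in the alkene plane, so O4 arrives on the C5 face and bromine on the face of the C6 hydroxyl, placing C8 trans to that hydroxyl; the primary hydroxyl would need a slower 6-exo closure.

Step 14
Reactants: 18 (2S,3S,5R)-2-{(R)-bromo[(2R,3R,5S,6R)-3,5-dibromo-6-ethyloxan-2-yl]methyl}-5-(hydroxymethyl)oxolan-3-ol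
Product: 19 (2R,4S,5S)-5-{(R)-bromo[(2R,3R,5S,6R)-3,5-dibromo-6-ethyloxan-2-yl]methyl}-4-hydroxyoxolane-2-carboxylic acid
Conditions: TEMPO (20 mol%), PhI(OAc)2, MeCN/H2O 1:1, rt
Reagents that add atoms: water O
Why: The oxoammonium oxidation takes a primary alcohol to the acid in the presence of a secondary one, as in the oxidation of nucleoside 5'-hydroxyls.

Step 15
Reactants: 19 (2R,4S,5S)-5-{(R)-bromo[(2R,3R,5S,6R)-3,5-dibromo-6-ethyloxan-2-yl]methyl}-4-hydroxyoxolane-2-carboxylic acid
Product: 20 (1R,4R,6S)-6-{(R)-bromo[(2R,3R,5S,6R)-3,5-dibromo-6-ethyloxan-2-yl]methyl}-2,5-dioxabicyclo[2.2.1]heptan-3-one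
Conditions: PPh3, diisopropyl azodicarboxylate, THF (0.01 M), 0 °C to rt
Reagents that add atoms: none
Why: Mitsunobu lactonisation: the C6 hydroxyl is activated by the phosphine/azodicarboxylate pair and displaced by the C3 carboxylate with inversion (6S to 6R), as in the conversion of trans-4-hydroxyproline into its bridged lactone. The trans hydroxy acid cannot lactonise by simple acylation, so only the invertive path closes the O(a) bridge.

Step 16
Reactants: 20 (1R,4R,6S)-6-{(R)-bromo[(2R,3R,5S,6R)-3,5-dibromo-6-ethyloxan-2-yl]methyl}-2,5-dioxabicyclo[2.2.1]heptan-3-one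
Product: 22 (1R,4R,6S)-6-{(R)-bromo[(2R,3R,5S,6R)-3,5-dibromo-6-ethyloxan-2-yl]methyl}-2,5-dioxabicyclo[2.2.1]heptan-3-yl acetate (C3 epimers), via aluminium lactolate 21 (not isolated)
Conditions: i-Bu2AlH, CH2Cl2, −78 °C; then pyridine, DMAP, Ac2O, −78 to −20 °C
Reagents that add atoms: acetic anhydride CC(=O)OC(C)=O; diisobutylaluminium hydride CC(C)C[AlH]CC(C)C
Why: One-pot reductive acetylation: the lactone is reduced to the tetrahedral aluminate 21 (the only compound that keeps the aluminium and its isobutyl groups), which is stable at −78 °C and is acetylated in place; the C3 configuration of 22 is irrelevant because it is ionised in the next step.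

Step 17
Reactants: 22 (1R,4R,6S)-6-{(R)-bromo[(2R,3R,5S,6R)-3,5-dibromo-6-ethyloxan-2-yl]methyl}-2,5-dioxabicyclo[2.2.1]heptan-3-yl acetate
Product: 24 {[(1R,3S,4R,6S)-6-{(R)-bromo[(2R,3R,5S,6R)-3,5-dibromo-6-ethyloxan-2-yl]methyl}-2,5-dioxabicyclo[2.2.1]heptan-3-yl]ethynyl}trimethylsilane, via oxocarbenium ion 23 (not isolated)
Conditions: K[Me3SiC≡CBF3], BF3·OEt2, MeCN, −40 to 0 °C
Reagents that add atoms: potassium trifluoro[(trimethylsilyl)ethynyl]borate C[Si](C)(C)C#C[B-](F)(F)F.[K+]
Why: Lewis-acid ionisation of the lactol acetate gives 23, which takes the alkynyltrifluoroborate as in C-alkynylation of cyclic acetals. Attack comes from the exo face, because the endo face lies under the O(b)–C7 bridge and its C8 substituent, so C3 is set as 3S.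

Step 18
Reactants: 24 {[(1R,3S,4R,6S)-6-{(R)-bromo[(2R,3R,5S,6R)-3,5-dibromo-6-ethyloxan-2-yl]methyl}-2,5-dioxabicyclo[2.2.1]heptan-3-yl]ethynyl}trimethylsilane
Product: 25 (1R,3S,4R,6S)-6-{(R)-bromo[(2R,3R,5S,6R)-3,5-dibromo-6-ethyloxan-2-yl]methyl}-3-ethynyl-2,5-dioxabicyclo[2.2.1]heptane
Conditions: K2CO3 (cat.), MeOH, 0 °C
Reagents that add atoms: none
Why: Methanolysis of the alkynyl–silicon bond; the conditions are mild enough for the secondary bromides, whose equatorial or hindered positions disfavour E2.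

## Compound list

1 | prop-2-yn-1-ol | C#CCO | starting material
2 | (E)-1-bromopent-2-ene | CC/C=C/CBr | starting material
3 | (E)-oct-5-en-2-yn-1-ol | OCC#CC/C=C/CC | intermediate
4 | (2E,5E)-octa-2,5-dien-1-ol | OC/C=C/C/C=C/CC | intermediate
5 | [(2S,3S)-3-[(E)-pent-2-en-1-yl]oxiran-2-yl]methanol | OC[C@@H]1O[C@H]1C/C=C/CC | intermediate
6 | tert-butyl{[(2S,3S)-3-[(E)-pent-2-en-1-yl]oxiran-2-yl]methoxy}diphenylsilane | CC(C)(C)[Si](c1ccccc1)(c1ccccc1)OC[C@@H]1O[C@H]1C/C=C/CC | intermediate
7 | bromonium ion of 6 at C12–C13 as its bromide salt (not isolated) | CC(C)(C)[Si](c1ccccc1)(c1ccccc1)OC[C@@H]1O[C@H]1C[C@@H]1[Br+][C@H]1CC.[Br-] | intermediate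
8 | bicyclic oxonium ion (1-oxoniabicyclo[3.1.0]hexane; O(c) bonded to C9, C10 and C13) as its bromide salt (not isolated) | CC(C)(C)[Si](c1ccccc1)(c1ccccc1)OC[C@H]1[C@@H]2C[C@H](Br)[C@@H](CC)[O+]12.[Br-] | intermediate
9 | tert-butyl{[(2S,3R,5S,6R)-3,5-dibromo-6-ethyloxan-2-yl]methoxy}diphenylsilane | CC(C)(C)[Si](c1ccccc1)(c1ccccc1)OC[C@@H]1O[C@H](CC)[C@@H](Br)C[C@H]1Br | intermediate
10 | [(2S,3R,5S,6R)-3,5-dibromo-6-ethyloxan-2-yl]methanol | OC[C@@H]1O[C@H](CC)[C@@H](Br)C[C@H]1Br | intermediate
11 | (2S,3R,5S,6R)-3,5-dibromo-6-ethyloxane-2-carbaldehyde | O=C[C@@H]1O[C@H](CC)[C@@H](Br)C[C@H]1Br | intermediate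
12 | (2R,3S,5R,6S)-3,5-dibromo-2-ethyl-6-ethynyloxane | C#C[C@@H]1O[C@H](CC)[C@@H](Br)C[C@H]1Br | intermediate
13 | 2-[(4R)-2,2-dimethyl-1,3-dioxolan-4-yl]ethan-1-ol | OCC[C@@H]1COC(C)(C)O1 | starting material
14 | 2-[(4R)-2,2-dimethyl-1,3-dioxolan-4-yl]acetaldehyde | O=CC[C@@H]1COC(C)(C)O1 | intermediate
15 | (2S)-4-[(2S,3R,5S,6R)-3,5-dibromo-6-ethyloxan-2-yl]-1-[(4R)-2,2-dimethyl-1,3-dioxolan-4-yl]but-3-yn-2-ol | CC1(C)OC[C@@H](C[C@H](O)C#C[C@@H]2O[C@H](CC)[C@@H](Br)C[C@H]2Br)O1 | intermediate
16 | (2S,3Z)-4-[(2S,3R,5S,6R)-3,5-dibromo-6-ethyloxan-2-yl]-1-[(4R)-2,2-dimethyl-1,3-dioxolan-4-yl]but-3-en-2-ol | CC1(C)OC[C@@H](C[C@H](O)/C=C\[C@@H]2O[C@H](CC)[C@@H](Br)C[C@H]2Br)O1 | intermediate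
17 | (2R,4S,5Z)-6-[(2S,3R,5S,6R)-3,5-dibromo-6-ethyloxan-2-yl]hex-5-ene-1,2,4-triol | OC[C@H](O)C[C@H](O)/C=C\[C@@H]1O[C@H](CC)[C@@H](Br)C[C@H]1Br | intermediate
18 | (2S,3S,5R)-2-{(R)-bromo[(2R,3R,5S,6R)-3,5-dibromo-6-ethyloxan-2-yl]methyl}-5-(hydroxymethyl)oxolan-3-ol | OC[C@H]1C[C@H](O)[C@H](O1)[C@@H](Br)[C@@H]2O[C@H](CC)[C@@H](Br)C[C@H]2Br | intermediate
19 | (2R,4S,5S)-5-{(R)-bromo[(2R,3R,5S,6R)-3,5-dibromo-6-ethyloxan-2-yl]methyl}-4-hydroxyoxolane-2-carboxylic acid | OC(=O)[C@H]1C[C@H](O)[C@H](O1)[C@@H](Br)[C@@H]2O[C@H](CC)[C@@H](Br)C[C@H]2Br | intermediate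
20 | (1R,4R,6S)-6-{(R)-bromo[(2R,3R,5S,6R)-3,5-dibromo-6-ethyloxan-2-yl]methyl}-2,5-dioxabicyclo[2.2.1]heptan-3-one | O=C1O[C@@H]2C[C@H]1O[C@@H]2[C@@H](Br)[C@@H]1O[C@H](CC)[C@@H](Br)C[C@H]1Br | intermediate
21 | diisobutylaluminium lactolate of 20 (tetrahedral aluminate at C3; not isolated) | CC(C)C[Al](CC(C)C)OC1O[C@@H]2C[C@H]1O[C@@H]2[C@@H](Br)[C@@H]1O[C@H](CC)[C@@H](Br)C[C@H]1Br | intermediate
22 | (1R,4R,6S)-6-{(R)-bromo[(2R,3R,5S,6R)-3,5-dibromo-6-ethyloxan-2-yl]methyl}-2,5-dioxabicyclo[2.2.1]heptan-3-yl acetate (C3 epimers) | CC(=O)OC1O[C@@H]2C[C@H]1O[C@@H]2[C@@H](Br)[C@@H]1O[C@H](CC)[C@@H](Br)C[C@H]1Br | intermediate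
23 | bicyclic oxocarbenium ion (C3=O(a)+; not isolated) | C1=[O+][C@@H]2C[C@H]1O[C@@H]2[C@@H](Br)[C@@H]1O[C@H](CC)[C@@H](Br)C[C@H]1Br | intermediate
24 | {[(1R,3S,4R,6S)-6-{(R)-bromo[(2R,3R,5S,6R)-3,5-dibromo-6-ethyloxan-2-yl]methyl}-2,5-dioxabicyclo[2.2.1]heptan-3-yl]ethynyl}trimethylsilane | C[Si](C)(C)C#C[C@@H]1O[C@@H]2C[C@H]1O[C@@H]2[C@@H](Br)[C@@H]1O[C@H](CC)[C@@H](Br)C[C@H]1Br | intermediate
25 | (1R,3S,4R,6S)-6-{(R)-bromo[(2R,3R,5S,6R)-3,5-dibromo-6-ethyloxan-2-yl]methyl}-3-ethynyl-2,5-dioxabicyclo[2.2.1]heptane | C#C[C@@H]1O[C@@H]2C[C@H]1O[C@@H]2[C@@H](Br)[C@@H]1O[C@H](CC)[C@@H](Br)C[C@H]1Br | target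

## Step count and risk

Total: 18 steps. Longest linear sequence: 17 steps (steps 1–8 and 10–18); step 9 is a one-step branch.

**Step 5 (key step, proposed new method).** Three things may go wrong. Bromide may capture the bromonium ion before the oxirane oxygen does, giving plain dibromination. The oxonium ion may be opened at C9 instead of C10, giving ring contraction to an oxolane. Facial selectivity on the alkene may be poor, giving the 2,6-trans oxane. The fallback uses known chemistry and sets out from 5. Ti(OiPr)4-mediated, C3-selective bromide opening of the epoxy alcohol gives (2S,3R,5E)-3-bromooct-5-ene-1,2-diol F1. Silylation of the primary hydroxyl gives (2S,3R,5E)-3-bromo-1-[(tert-butyldiphenylsilyl)oxy]oct-5-en-2-ol F2. N-Bromosuccinimide bromoetherification of F2 through the C9 hydroxyl should give 9 together with the 5-exo product tert-butyl{[(2S,3R,5R)-3-bromo-5-[(1S)-1-bromopropyl]oxolan-2-yl]methoxy}diphenylsilane F3. F3 is then isomerised to 9 by the known ring expansion of β-bromo ethers through a bicyclic oxonium ion (ZnBr2, or AgBF4 followed by Bu4NBr). The fallback returns at 9.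

**Step 8.** The α-alkoxy-β-bromo aldehyde may lose HBr by E1cB under carbonate in methanol before it is homologated. The fallback sets out from 11 and avoids the alkyne. Stork–Zhao olefination (Ph3P=CHI at −78 °C) gives (2R,3S,5R,6S)-3,5-dibromo-2-ethyl-6-[(Z)-2-iodoethenyl]oxane F4. Nozaki–Hiyama–Kishi coupling of F4 with 14 (CrCl2, NiCl2 cat.) gives the Z allylic alcohol directly. The 6S epimer is separated, and the fallback returns at 16.

**Step 13.** The primary hydroxyl may compete by 6-exo closure, water or succinimide may capture the bromonium intermediate, or the rotamer with the C6 oxygen in the alkene plane may erode facial selectivity. The fallback sets out from 17. Selective silylation of the primary hydroxyl gives (2R,4S,5Z)-1-[(tert-butyldiphenylsilyl)oxy]-6-[(2S,3R,5S,6R)-3,5-dibromo-6-ethyloxan-2-yl]hex-5-ene-2,4-diol F5, which leaves O4 as the only nucleophile in reach. Cyclisation gives (2S,3S,5R)-2-{(R)-bromo[(2R,3R,5S,6R)-3,5-dibromo-6-ethyloxan-2-yl]methyl}-5-{[(tert-butyldiphenylsilyl)oxy]methyl}oxolan-3-ol F6, and HF·pyridine returns the route to 18.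

**Step 15.** The activated C6 oxygen may eliminate toward C5 or C7 in place of being displaced, or the carboxylate may be activated and fail to close because of the strain of the bridged lactone and crowding by the cis C7 substituent. The fallback sets out from 19. Esterification with trimethylsilyldiazomethane gives methyl (2R,4S,5S)-5-{(R)-bromo[(2R,3R,5S,6R)-3,5-dibromo-6-ethyloxan-2-yl]methyl}-4-hydroxyoxolane-2-carboxylate F7. Mesylation gives methyl (2R,4S,5S)-5-{(R)-bromo[(2R,3R,5S,6R)-3,5-dibromo-6-ethyloxan-2-yl]methyl}-4-[(methanesulfonyl)oxy]oxolane-2-carboxylate F8. Neutral ester cleavage with Me3SnOH gives (2R,4S,5S)-5-{(R)-bromo[(2R,3R,5S,6R)-3,5-dibromo-6-ethyloxan-2-yl]methyl}-4-[(methanesulfonyl)oxy]oxolane-2-carboxylic acid F9. Cs2CO3 in DMF then lets the carboxylate displace the mesylate with inversion. The fallback returns at 20.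

**Step 17.** The strained oxocarbenium ion may be captured too slowly, so that acetate returns or the ion fragments, or the nucleophile may be too weak. The fallback sets out from 20 and moves the C3 bond formation from C–C to C–O. Reduction with i-Bu2AlH gives the lactol (1R,4R,6S)-6-{(R)-bromo[(2R,3R,5S,6R)-3,5-dibromo-6-ethyloxan-2-yl]methyl}-2,5-dioxabicyclo[2.2.1]heptan-3-ol F10. Ethynylmagnesium bromide opens it to (2S,3R,5R)-2-{(R)-bromo[(2R,3R,5S,6R)-3,5-dibromo-6-ethyloxan-2-yl]methyl}-5-(1-hydroxyprop-2-yn-1-yl)oxolan-3-ol F11 (carbinol epimers). Co2(CO)8 converts this diol into its Co2(CO)6 alkyne complex F12. BF3·OEt2 triggers a Nicholas etherification by the C6 hydroxyl, which should converge both epimers on the exo-ethynyl bicycle as its Co2(CO)6 alkyne complex F13. (NH4)2Ce(NO3)6 removes the metal and returns the route at 25.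

## Further compounds

F1 | step 5 | (2S,3R,5E)-3-bromooct-5-ene-1,2-diol | OC[C@H](O)[C@H](Br)C/C=C/CC
F2 | step 5 | (2S,3R,5E)-3-bromo-1-[(tert-butyldiphenylsilyl)oxy]oct-5-en-2-ol | CC(C)(C)[Si](c1ccccc1)(c1ccccc1)OC[C@H](O)[C@H](Br)C/C=C/CC
F3 | step 5 | tert-butyl{[(2S,3R,5R)-3-bromo-5-[(1S)-1-bromopropyl]oxolan-2-yl]methoxy}diphenylsilane | CC[C@H](Br)[C@H]1C[C@@H](Br)[C@H](CO[Si](c2ccccc2)(c2ccccc2)C(C)(C)C)O1
F4 | step 8 | (2R,3S,5R,6S)-3,5-dibromo-2-ethyl-6-[(Z)-2-iodoethenyl]oxane | I/C=C\[C@@H]1O[C@H](CC)[C@@H](Br)C[C@H]1Br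
F5 | step 13 | (2R,4S,5Z)-1-[(tert-butyldiphenylsilyl)oxy]-6-[(2S,3R,5S,6R)-3,5-dibromo-6-ethyloxan-2-yl]hex-5-ene-2,4-diol | CC(C)(C)[Si](c1ccccc1)(c1ccccc1)OC[C@H](O)C[C@H](O)/C=C\[C@@H]1O[C@H](CC)[C@@H](Br)C[C@H]1Br
F6 | step 13 | (2S,3S,5R)-2-{(R)-bromo[(2R,3R,5S,6R)-3,5-dibromo-6-ethyloxan-2-yl]methyl}-5-{[(tert-butyldiphenylsilyl)oxy]methyl}oxolan-3-ol | CC(C)(C)[Si](c1ccccc1)(c1ccccc1)OC[C@H]1C[C@H](O)[C@H](O1)[C@@H](Br)[C@@H]2O[C@H](CC)[C@@H](Br)C[C@H]2Br
F7 | step 15 | methyl (2R,4S,5S)-5-{(R)-bromo[(2R,3R,5S,6R)-3,5-dibromo-6-ethyloxan-2-yl]methyl}-4-hydroxyoxolane-2-carboxylate | COC(=O)[C@H]1C[C@H](O)[C@H](O1)[C@@H](Br)[C@@H]2O[C@H](CC)[C@@H](Br)C[C@H]2Br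
F8 | step 15 | methyl (2R,4S,5S)-5-{(R)-bromo[(2R,3R,5S,6R)-3,5-dibromo-6-ethyloxan-2-yl]methyl}-4-[(methanesulfonyl)oxy]oxolane-2-carboxylate | COC(=O)[C@H]1C[C@H](OS(C)(=O)=O)[C@H](O1)[C@@H](Br)[C@@H]2O[C@H](CC)[C@@H](Br)C[C@H]2Br
F9 | step 15 | (2R,4S,5S)-5-{(R)-bromo[(2R,3R,5S,6R)-3,5-dibromo-6-ethyloxan-2-yl]methyl}-4-[(methanesulfonyl)oxy]oxolane-2-carboxylic acid | OC(=O)[C@H]1C[C@H](OS(C)(=O)=O)[C@H](O1)[C@@H](Br)[C@@H]2O[C@H](CC)[C@@H](Br)C[C@H]2Br
F10 | step 17 | (1R,4R,6S)-6-{(R)-bromo[(2R,3R,5S,6R)-3,5-dibromo-6-ethyloxan-2-yl]methyl}-2,5-dioxabicyclo[2.2.1]heptan-3-ol (C3 epimers) | OC1O[C@@H]2C[C@H]1O[C@@H]2[C@@H](Br)[C@@H]1O[C@H](CC)[C@@H](Br)C[C@H]1Br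
F11 | step 17 | (2S,3R,5R)-2-{(R)-bromo[(2R,3R,5S,6R)-3,5-dibromo-6-ethyloxan-2-yl]methyl}-5-(1-hydroxyprop-2-yn-1-yl)oxolan-3-ol (carbinol epimers) | C#CC(O)[C@H]1C[C@@H](O)[C@H](O1)[C@@H](Br)[C@@H]2O[C@H](CC)[C@@H](Br)C[C@H]2Br
F12 | step 17 | Co2(CO)6 complex of the alkyne of F11 | C#CC(O)[C@H]1C[C@@H](O)[C@H](O1)[C@@H](Br)[C@@H]2O[C@H](CC)[C@@H](Br)C[C@H]2Br.[Co].[Co].[C-]#[O+].[C-]#[O+].[C-]#[O+].[C-]#[O+].[C-]#[O+].[C-]#[O+]
F13 | step 17 | Co2(CO)6 complex of the alkyne of 25 | C#C[C@@H]1O[C@@H]2C[C@H]1O[C@@H]2[C@@H](Br)[C@@H]1O[C@H](CC)[C@@H](Br)C[C@H]1Br.[Co].[Co].[C-]#[O+].[C-]#[O+].[C-]#[O+].[C-]#[O+].[C-]#[O+].[C-]#[O+]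
A1 | alternative 1 | (2S,3S,5R,6R)-2-{[(tert-butyldiphenylsilyl)oxy]methyl}-6-ethyloxane-3,5-diol | CC(C)(C)[Si](c1ccccc1)(c1ccccc1)OC[C@@H]1O[C@H](CC)[C@H](O)C[C@@H]1O
A2 | alternative 2 | (3E,6R,7S,8R)-8-bromo-8-[(2R,3R,5S,6R)-3,5-dibromo-6-ethyloxan-2-yl]oct-3-en-1-yne-6,7-diol | C#C/C=C/C[C@@H](O)[C@H](O)[C@@H](Br)[C@@H]1O[C@H](CC)[C@@H](Br)C[C@H]1Br
A3 | alternative 3 | (2S,3R,5R)-5-[(Z)-2-[(2S,3R,5S,6R)-3,5-dibromo-6-ethyloxan-2-yl]ethenyl]-2-ethynyloxolan-3-ol | C#C[C@@H]1O[C@H](C[C@H]1O)/C=C\[C@@H]1O[C@H](CC)[C@@H](Br)C[C@H]1Br
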